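**Retrosynthetic overview**
1. Target 18 comes from global O-demethylation of its hexadecamethyl ether 16. All six benzene rings are bought and none is built; the rings are called A to F from the 2,4,6-trihydroxyphenoxy end.
2. 16 is cut at the D–O–E ether: Ullmann coupling of tetramer phenol 13 (rings A–D) with aryl bromide 15 (rings E–F).
3. 13 comes by Dakin oxidation from aldehyde 11, which is cut at the B–O–C ether: Ullmann coupling of dimer phenol 8 (rings A–B) with bromo-aldehyde 10 (rings C–D).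
4. 8 and 10 both come from SNAr of a 2,6-dimethoxyphenol (5 or 9) on fluoro-aldehyde 4, whose CHO activates the C–F bond and is then a latent OH (Dakin). 15 comes from Chan–Lam coupling of 9 with boronic acid 14.
5. Order of ring joining: A+B, C+D, AB+CD, E+F, ABCD+EF.

Assumption: the target has no stereocentre and no hindered axis, so the compound itself is the "single enantiomer"; 1, 5, 9 and 14 are taken as catalogue compounds.

**Route**

Step 1
Reactants: 1 5-fluoro-1,2,3-trimethoxybenzene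
Product: 4 6-fluoro-2,3,4-trimethoxybenzaldehyde, via aryllithium 2 (not isolated), via lithium aminoalkoxide 3 (not isolated)
Conditions: n-BuLi (1.05 equiv), THF, −78 °C, 1 h; DMF (1.5 equiv), −78 to 0 °C; 1 M HCl
Reagents that add atoms: DMF, CN(C)C=O
Why: Directed ortho-metalation at the only kind of ring C–H (flanked by F and OMe, kept at −78 °C so that no LiF is lost to an aryne) followed by DMF formylation; the carbinol carbon of 3 is a transient racemic centre that collapses to the planar CHO.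

Step 2
Reactants: 5 2,4,6-trimethoxyphenol; 4 6-fluoro-2,3,4-trimethoxybenzaldehyde
Product: 6 2,3,4-trimethoxy-6-(2,4,6-trimethoxyphenoxy)benzaldehyde
Conditions: 5 (1.1 equiv), K2CO3 (2 equiv), DMF, 110 °C, Ar
Reagents that add atoms: none
Why: SNAr, in which the ortho-formyl group stabilises the Meisenheimer adduct so that the hindered but electron-rich phenoxide displaces fluoride; no stereocentre is formed.

Step 3
Reactants: 6 2,3,4-trimethoxy-6-(2,4,6-trimethoxyphenoxy)benzaldehyde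
Product: 8 2,3,4-trimethoxy-6-(2,4,6-trimethoxyphenoxy)phenol, via aryl formate 7 (not isolated)
Conditions: mCPBA (1.3 equiv), CH2Cl2, 0 °C to rt; aq. Na2S2O3/NaHCO3 wash; K2CO3 (0.2 equiv), MeOH, rt, Ar
Reagents that add atoms: mCPBA (3-chloroperoxybenzoic acid), OOC(=O)c1cccc(Cl)c1
Why: Dakin-type Baeyer–Villiger oxidation, in which the electron-rich aryl group migrates to give formate 7, and base-catalysed methanolysis then frees the phenol; no stereocentre is formed.

Step 4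
Reactants: 9 4-bromo-2,6-dimethoxyphenol; 4 6-fluoro-2,3,4-trimethoxybenzaldehyde
Product: 10 6-(4-bromo-2,6-dimethoxyphenoxy)-2,3,4-trimethoxybenzaldehyde
Conditions: 9 (1.1 equiv), K2CO3 (2 equiv), DMF, 110 °C, Ar
Reagents that add atoms: none
Why: The same SNAr as in step 2; the unactivated C–Br bond of 9 is inert because no transition metal is present.

Step 5
Reactants: 8 2,3,4-trimethoxy-6-(2,4,6-trimethoxyphenoxy)phenol; 10 6-(4-bromo-2,6-dimethoxyphenoxy)-2,3,4-trimethoxybenzaldehyde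
Product: 11 rings A–D aldehyde, 6-{2,6-dimethoxy-4-[2,3,4-trimethoxy-6-(2,4,6-trimethoxyphenoxy)phenoxy]phenoxy}-2,3,4-trimethoxybenzaldehyde
Conditions: 8 (1.2 equiv), CuI (0.2 equiv), picolinic acid (0.4 equiv), K3PO4 (2 equiv), DMSO, 100 °C, Ar
Reagents that add atoms: none
Why: Ullmann-type C–O coupling in which the ligated monovalent copper phenoxide of the hindered phenol arylates at a C–Br carbon with two free ortho positions, while the non-enolisable aldehyde is a spectator; no stereocentre is formed.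

Step 6
Reactants: 11 rings A–D aldehyde
Product: 13 rings A–D phenol, 6-{2,6-dimethoxy-4-[2,3,4-trimethoxy-6-(2,4,6-trimethoxyphenoxy)phenoxy]phenoxy}-2,3,4-trimethoxyphenol, via aryl formate 12 (not isolated)
Conditions: mCPBA (1.3 equiv), CH2Cl2, 0 °C to rt; aq. Na2S2O3/NaHCO3 wash; K2CO3 (0.2 equiv), MeOH, rt, Ar
Reagents that add atoms: mCPBA (3-chloroperoxybenzoic acid), OOC(=O)c1cccc(Cl)c1
Why: Dakin-type Baeyer–Villiger oxidation as in step 3, the tetra-oxygenated ring D migrating in preference to hydride, then formate methanolysis; no stereocentre is formed.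

Step 7
Reactants: 9 4-bromo-2,6-dimethoxyphenol; 14 (3,4,5-trimethoxyphenyl)boronic acid
Product: 15 5-bromo-1,3-dimethoxy-2-(3,4,5-trimethoxyphenoxy)benzene
Conditions: 14 (2 equiv), Cu(OAc)2 (1 equiv, turned over by O2), pyridine (5 equiv), 4 Å MS, CH2Cl2, dry air, rt, 48 h
Reagents that add atoms: none
Why: Chan–Lam oxidative O-arylation with divalent copper acetate at room temperature, which leaves the C–Br bond untouched because no low-valent metal is present to insert into it.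

Step 8
Reactants: 13 rings A–D phenol; 15 5-bromo-1,3-dimethoxy-2-(3,4,5-trimethoxyphenoxy)benzene
Product: 16 hexadecamethyl ether of the target
Conditions: 15 (1.5 equiv), CuI (0.3 equiv), picolinic acid (0.6 equiv), K3PO4 (2.5 equiv), DMSO, 110 °C, Ar
Reagents that add atoms: none
Why: A second Ullmann-type C–O coupling of the same kind as step 5 (hindered 2-aryloxy-6-methoxyphenol, ortho-unsubstituted aryl bromide), with no other reactive group left in either partner.

Step 9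
Reactants: 16 hexadecamethyl ether of the target
Product: 18 CNP0218077.0, via hexadecakis(dibromoboryl) ether 17 (not isolated)
Conditions: BBr3 (1 M in CH2Cl2, 40 equiv), CH2Cl2, −78 °C to rt, 24 h, Ar; MeOH/H2O, 0 °C; Sephadex LH-20 (degassed MeOH)
Reagents that add atoms: none
Why: Lewis-acid ether cleavage in which BBr3 binds each methoxy oxygen and bromide attacks the methyl carbon (SN2), so only the sixteen O–CH3 bonds break; the diaryl ether bonds have no sp3 carbon to attack and survive, and hydrolysis of the borates gives the achiral hexadecaphenol.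

**Compound list**
1 | 5-fluoro-1,2,3-trimethoxybenzene | COc1cc(F)cc(OC)c1OC | starting material
2 | (6-fluoro-2,3,4-trimethoxyphenyl)lithium, not isolated | [Li]c1c(F)cc(OC)c(OC)c1OC | intermediate
3 | lithium (dimethylamino)(6-fluoro-2,3,4-trimethoxyphenyl)methanolate, racemic, not isolated | [Li+].[O-]C(N(C)C)c1c(F)cc(OC)c(OC)c1OC | intermediate
4 | 6-fluoro-2,3,4-trimethoxybenzaldehyde (source of rings B and D) | O=Cc1c(F)cc(OC)c(OC)c1OC | intermediate
5 | 2,4,6-trimethoxyphenol (ring A) | COc1cc(OC)c(O)c(OC)c1 | starting material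
6 | 2,3,4-trimethoxy-6-(2,4,6-trimethoxyphenoxy)benzaldehyde (rings A–B) | O=Cc1c(Oc2c(OC)cc(OC)cc2OC)cc(OC)c(OC)c1OC | intermediate
7 | 2,3,4-trimethoxy-6-(2,4,6-trimethoxyphenoxy)phenyl formate, not isolated | O=COc1c(Oc2c(OC)cc(OC)cc2OC)cc(OC)c(OC)c1OC | intermediate
8 | 2,3,4-trimethoxy-6-(2,4,6-trimethoxyphenoxy)phenol (rings A–B) | Oc1c(Oc2c(OC)cc(OC)cc2OC)cc(OC)c(OC)c1OC | intermediate
9 | 4-bromo-2,6-dimethoxyphenol (source of rings C and E) | COc1cc(Br)cc(OC)c1O | starting material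
10 | 6-(4-bromo-2,6-dimethoxyphenoxy)-2,3,4-trimethoxybenzaldehyde (rings C–D) | O=Cc1c(Oc2c(OC)cc(Br)cc2OC)cc(OC)c(OC)c1OC | intermediate
11 | 6-{2,6-dimethoxy-4-[2,3,4-trimethoxy-6-(2,4,6-trimethoxyphenoxy)phenoxy]phenoxy}-2,3,4-trimethoxybenzaldehyde (rings A–D) | O=Cc1c(Oc2c(OC)cc(Oc3c(Oc4c(OC)cc(OC)cc4OC)cc(OC)c(OC)c3OC)cc2OC)cc(OC)c(OC)c1OC | intermediate
12 | formate ester of 13 (aryl formate in place of the CHO of 11), not isolated | O=COc1c(Oc2c(OC)cc(Oc3c(Oc4c(OC)cc(OC)cc4OC)cc(OC)c(OC)c3OC)cc2OC)cc(OC)c(OC)c1OC | intermediate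
13 | 6-{2,6-dimethoxy-4-[2,3,4-trimethoxy-6-(2,4,6-trimethoxyphenoxy)phenoxy]phenoxy}-2,3,4-trimethoxyphenol (rings A–D) | Oc1c(Oc2c(OC)cc(Oc3c(Oc4c(OC)cc(OC)cc4OC)cc(OC)c(OC)c3OC)cc2OC)cc(OC)c(OC)c1OC | intermediate
14 | (3,4,5-trimethoxyphenyl)boronic acid (ring F) | COc1cc(B(O)O)cc(OC)c1OC | starting material
15 | 5-bromo-1,3-dimethoxy-2-(3,4,5-trimethoxyphenoxy)benzene (rings E–F) | COc1cc(Br)cc(OC)c1Oc1cc(OC)c(OC)c(OC)c1 | intermediate
16 | hexadecamethyl ether of the target (every OH of 18 as OMe) | COc1cc(OC)c(Oc2cc(OC)c(OC)c(OC)c2Oc2cc(OC)c(Oc3cc(OC)c(OC)c(OC)c3Oc3cc(OC)c(Oc4cc(OC)c(OC)c(OC)c4)c(OC)c3)c(OC)c2)c(OC)c1 | intermediate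
17 | hexadecakis(dibromoboryl) ether of the target (every OH of 18 as O–BBr2, drawn in its simplest form), not isolated | BrB(Br)Oc1cc(OB(Br)Br)c(Oc2cc(OB(Br)Br)c(OB(Br)Br)c(OB(Br)Br)c2Oc2cc(OB(Br)Br)c(Oc3cc(OB(Br)Br)c(OB(Br)Br)c(OB(Br)Br)c3Oc3cc(OB(Br)Br)c(Oc4cc(OB(Br)Br)c(OB(Br)Br)c(OB(Br)Br)c4)c(OB(Br)Br)c3)c(OB(Br)Br)c2)c(OB(Br)Br)c1 | intermediate
18 | CNP0218077.0: linear hexamer; ring A 2,4,6-trihydroxyphenoxy, rings B and D 3,4,5-trihydroxy-1,2-phenylenedioxy, rings C and E 2,6-dihydroxy-1,4-phenylenedioxy, ring F 3,4,5-trihydroxyphenyl; achiral | Oc1cc(O)c(Oc2cc(O)c(O)c(O)c2Oc2cc(O)c(Oc3cc(O)c(O)c(O)c3Oc3cc(O)c(Oc4cc(O)c(O)c(O)c4)c(O)c3)c(O)c2)c(O)c1 | target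

**Totals and risks**

Total step count: 9. Longest linear sequence: 7 steps (1, 2, 3, 5, 6, 8, 9).

The three steps most likely to fail are 8, 5 and 9, with step 8 the most exposed. They are given below in step order.

Step 5 (Ullmann coupling of 8 with 10; a hindered phenol and an electron-rich bromide). The fallback replaces copper catalysis by a metal-free SNAr/Dakin growth, sets out from 8 and comes back at 11. Phenol 8 is heated with catalogue 4-fluoro-2,6-dimethoxybenzaldehyde (O=Cc1c(OC)cc(F)cc1OC) and K2CO3 in DMF at 110 °C, where the para-formyl group activates the fluoride, to give the rings A–C aldehyde F1. mCPBA in CH2Cl2 converts it into the rings A–C formate F2, which K2CO3/MeOH cleaves to the rings A–C phenol F3. SNAr of F3 on fluoro-aldehyde 4 (K2CO3, DMF, 110 °C) then gives 11.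

Step 8 (Ullmann coupling of 13 with 15; the largest and most hindered phenol). The fallback again grows the chain by SNAr/Dakin one ring at a time, sets out from 13 and comes back at 16. Phenol 13 and 4-fluoro-2,6-dimethoxybenzaldehyde (K2CO3, DMF, 110 °C) give the rings A–E aldehyde F4. mCPBA gives the rings A–E formate F5, and K2CO3/MeOH gives the rings A–E phenol F6. A second SNAr with the same fluoro-aldehyde gives the rings A–F aldehyde F7. mCPBA gives the rings A–F formate F8, and methanolysis gives the rings A–F phenol F9, whose ring F is 4-hydroxy-3,5-dimethoxyphenyl. O-Methylation with MeI and K2CO3 in acetone gives 16.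

Step 9 (sixteen demethylations and isolation of an air-sensitive polyphenol). The fallback changes the isolation strategy to derivatise, purify and release; it sets out from 16 and comes back at 18. After BBr3 treatment and methanol quench as in step 9, the crude polyphenol is not purified but acetylated directly (Ac2O, pyridine, DMAP cat., rt, Ar) to the hexadecaacetate F10. This is stable to air and is purified on silica. Acid-catalysed methanolysis under argon (HCl in degassed MeOH, rt), which never generates oxidisable phenolates, then releases 18 after evaporation.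

**Further compounds**
F1 | step 5 | 2,6-dimethoxy-4-[2,3,4-trimethoxy-6-(2,4,6-trimethoxyphenoxy)phenoxy]benzaldehyde (rings A–C aldehyde) | O=Cc1c(OC)cc(Oc2c(Oc3c(OC)cc(OC)cc3OC)cc(OC)c(OC)c2OC)cc1OC
F2 | step 5 | 2,6-dimethoxy-4-[2,3,4-trimethoxy-6-(2,4,6-trimethoxyphenoxy)phenoxy]phenyl formate (rings A–C formate) | O=COc1c(OC)cc(Oc2c(Oc3c(OC)cc(OC)cc3OC)cc(OC)c(OC)c2OC)cc1OC
F3 | step 5 | 2,6-dimethoxy-4-[2,3,4-trimethoxy-6-(2,4,6-trimethoxyphenoxy)phenoxy]phenol (rings A–C phenol) | Oc1c(OC)cc(Oc2c(Oc3c(OC)cc(OC)cc3OC)cc(OC)c(OC)c2OC)cc1OC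
F4 | step 8 | rings A–E aldehyde: 13 O-arylated on its free OH by a 4-formyl-3,5-dimethoxyphenyl group | O=Cc1c(OC)cc(Oc2c(Oc3c(OC)cc(Oc4c(Oc5c(OC)cc(OC)cc5OC)cc(OC)c(OC)c4OC)cc3OC)cc(OC)c(OC)c2OC)cc1OC
F5 | step 8 | rings A–E formate: F4 with O–CHO in place of CHO | O=COc1c(OC)cc(Oc2c(Oc3c(OC)cc(Oc4c(Oc5c(OC)cc(OC)cc5OC)cc(OC)c(OC)c4OC)cc3OC)cc(OC)c(OC)c2OC)cc1OC
F6 | step 8 | rings A–E phenol: F4 with OH in place of CHO | Oc1c(OC)cc(Oc2c(Oc3c(OC)cc(Oc4c(Oc5c(OC)cc(OC)cc5OC)cc(OC)c(OC)c4OC)cc3OC)cc(OC)c(OC)c2OC)cc1OC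
F7 | step 8 | rings A–F aldehyde: F6 O-arylated on its free OH by a 4-formyl-3,5-dimethoxyphenyl group | O=Cc1c(OC)cc(Oc2c(OC)cc(Oc3c(Oc4c(OC)cc(Oc5c(Oc6c(OC)cc(OC)cc6OC)cc(OC)c(OC)c5OC)cc4OC)cc(OC)c(OC)c3OC)cc2OC)cc1OC
F8 | step 8 | rings A–F formate: F7 with O–CHO in place of CHO | O=COc1c(OC)cc(Oc2c(OC)cc(Oc3c(Oc4c(OC)cc(Oc5c(Oc6c(OC)cc(OC)cc6OC)cc(OC)c(OC)c5OC)cc4OC)cc(OC)c(OC)c3OC)cc2OC)cc1OC
F9 | step 8 | rings A–F phenol: 16 with OH in place of the 4-OMe of ring F | Oc1c(OC)cc(Oc2c(OC)cc(Oc3c(Oc4c(OC)cc(Oc5c(Oc6c(OC)cc(OC)cc6OC)cc(OC)c(OC)c5OC)cc4OC)cc(OC)c(OC)c3OC)cc2OC)cc1OC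
F10 | step 9 | hexadecaacetate of 18 (every OH as OAc) | CC(=O)Oc1cc(OC(C)=O)c(Oc2cc(OC(C)=O)c(OC(C)=O)c(OC(C)=O)c2Oc2cc(OC(C)=O)c(Oc3cc(OC(C)=O)c(OC(C)=O)c(OC(C)=O)c3Oc3cc(OC(C)=O)c(Oc4cc(OC(C)=O)c(OC(C)=O)c(OC(C)=O)c4)c(OC(C)=O)c3)c(OC(C)=O)c2)c(OC(C)=O)c1
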